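The six-membered ring is cut at C4–C5 and O1–C6, which removes C5, C6 and the methyl group as a propyne unit and leaves O1–C2–C3–C4(=O), the atoms of a β-lactone. The key step is a strain-driven formal insertion of propyne into the acyl C–O bond of (4R)-4-alkyloxetan-2-one 5: a propynyl anion opens the four-membered ring at the acyl carbon (C4–C5), and the liberated C2 hydroxyl closes onto the ynone terminus (O1–C6) in the same flask. It exploits the β-oxy-carbonyl relationship of O1 and C4 in the dihydropyranone ring. Lactone 5 comes from (15Z)-tetracos-15-enal by a catalytic asymmetric ketene cycloaddition that sets C2.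

Key step: step 3

Remark: in step 2 the quinidine-derived catalyst is assumed to give the (4R)-4-alkyl lactone and its quinine-derived pseudo-enantiomer the (4S) series. The sense is to be confirmed on lactone 5 before it is carried on, and the other alkaloid is used if it proves reversed.

Step 1
Reactants: 1 methyl (15Z)-tetracos-15-enoate (methyl nervonate)
Product: 2 (15Z)-tetracos-15-enal
Conditions: i-Bu2AlH (1.1 equiv), CH2Cl2, −78 °C; then MeOH, aq. KNaC4H4O6 (Rochelle salt)
Reagents that add atoms: none
Why: Partial hydride reduction of an ester, in which the aluminium hemiacetal is stable at −78 °C and releases the aldehyde only on work-up, while the isolated Z-alkene is inert to the hydride.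

Step 2
Reactants: 2 (15Z)-tetracos-15-enal, 3 acetyl chloride
Product: 5 (4R)-4-[(14Z)-tricos-14-en-1-yl]oxetan-2-one, via ketene 4 (not isolated)
Conditions: O-trimethylsilylquinidine (10 mol %), LiClO4 (1 equiv), i-Pr2NEt, CH2Cl2/Et2O, −78 °C, slow addition of 3
Reagents that add atoms: acetyl chloride 3, CC(=O)Cl
Why: Nucleophile-catalysed acyl halide–aldehyde cyclocondensation (formal [2+2] ketene–aldehyde cycloaddition), in which the silylated alkaloid turns ketene 4 into a chiral ammonium enolate that undergoes a LiClO4-organised aldol addition to 2 and then lactonises, the alkaloid selecting the aldehyde face and so setting C4 of the lactone as (R).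

Step 3
Reactants: 5 (4R)-4-[(14Z)-tricos-14-en-1-yl]oxetan-2-one, 6 1-propynyllithium
Product: 8 (2R)-6-methyl-2-[(14Z)-tricos-14-en-1-yl]-2,3-dihydro-4H-pyran-4-one, via hydroxy ynone 7 (not isolated)
Conditions: 6 (LiC≡CCH3, 1.5 equiv), BF3·OEt2 (1.5 equiv), THF, −78 °C, then 5; then p-TsOH·H2O (3 equiv), MeOH, −78 → 40 °C
Reagents that add atoms: 1-propynyllithium 6, [Li]C#CC
Why: The hard alkynyl nucleophile formed from 6 and BF3·OEt2 adds to the lactone carbonyl and the adduct collapses with cleavage of the acyl–O bond, driven by release of the four-membered ring strain, to give the O-borylated form of β-hydroxy ynone 7 (C4–C5 bond); acidification frees the hydroxyl, which adds to the activated ynone at the methyl-bearing alkyne carbon (O1–C6 bond), and the allenol tautomerises to the vinylogous ester. The closest known reaction types are the BF3-mediated alkynylation of lactones to hydroxy ynones and the acid-catalysed cycloisomerisation of β-hydroxy ynones to 2,3-dihydro-4H-pyran-4-ones, run here in one flask. The six-membered ring closes in the 6-endo-dig mode, which is the Michael-type and electronically matched position, whereas 5-exo-dig closure would be anti-Michael. No stereocentre is created, and C2 is carried over from 5 with retention because its C–O bond is never broken. The step needs acyl–O rather than alkyl–O cleavage of the lactone and mono-addition of the acetylide: the hard lithium/boron acetylide at −78 °C and the secondary, chain-shielded C4 of 5 favour attack at the carbonyl, and the borylated adduct does not expose a free ynone to the reagent before the acid quench. Methanol or water that adds to the ynone under the acid gives a β-methoxy enone or a 1,3-diketone, both of which close to the same product.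

Compound list
1 | methyl (15Z)-tetracos-15-enoate (methyl nervonate) | CCCCCCCC/C=C\CCCCCCCCCCCCCC(=O)OC | starting material
2 | (15Z)-tetracos-15-enal | CCCCCCCC/C=C\CCCCCCCCCCCCCC=O | intermediate
3 | acetyl chloride | CC(=O)Cl | starting material
4 | ketene (ethenone), formed in the flask | C=C=O | intermediate
5 | (4R)-4-[(14Z)-tricos-14-en-1-yl]oxetan-2-one | CCCCCCCC/C=C\CCCCCCCCCCCCC[C@@H]1CC(=O)O1 | intermediate
6 | 1-propynyllithium | [Li]C#CC | starting material
7 | (6R,20Z)-6-hydroxynonacos-20-en-2-yn-4-one, formed in the flask | CCCCCCCC/C=C\CCCCCCCCCCCCC[C@@H](O)CC(=O)C#CC | intermediate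
8 | (2R)-6-methyl-2-[(14Z)-tricos-14-en-1-yl]-2,3-dihydro-4H-pyran-4-one | CCCCCCCC/C=C\CCCCCCCCCCCCC[C@@H]1CC(=O)C=C(C)O1 | target

Total step count: 3
Longest linear sequence: 3 steps (1 → 2 → 5 → 8)

Steps most likely to fail

1. Step 3 (key step). The acetylide may attack C4 of the lactone with alkyl–O cleavage, a second acetylide may add to the ynone once it is set free, or the β-hydroxy ynone may dehydrate under the acid in place of ring closure. Fallback, from 5 and back at 7: lactone 5 is opened at the acyl carbon with MeNH(OMe)·HCl and Me2AlCl (CH2Cl2, −30 °C to rt) to the Weinreb amide (3R,17Z)-3-hydroxy-N-methoxy-N-methylhexacos-17-enamide F1. CH3C≡CMgBr (3 equiv, THF, 0 °C) then gives hydroxy ynone 7 through a magnesium-chelated tetrahedral intermediate that cannot take up a second acetylide. Here 7 is isolated and closed to 8 with Ph3PAuCl/AgOTf (cat., CH2Cl2, rt) under neutral π-acid catalysis.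

2. Step 2. The long-chain aldehyde may precipitate at −78 °C, so that conversion is slow and ketene dimerisation takes over, or facial control may be insufficient or of the opposite sense. Fallback, from 2 and back at 5: aldehyde 2 is homologated with ethyl diazoacetate and SnCl2 (cat., CH2Cl2, rt; Roskamp reaction) to ethyl (17Z)-3-oxohexacos-17-enoate F2. Noyori hydrogenation of the ketone with [RuCl2((R)-BINAP)] (H2, EtOH, low pressure, so that the isolated Z-alkene is not touched) gives ethyl (3R,17Z)-3-hydroxyhexacos-17-enoate F3, the (R)-ligand delivering the (3R)-alcohol as for simple 3-oxoalkanoates. LiOH (THF/H2O) gives (3R,17Z)-3-hydroxyhexacos-17-enoic acid F4. PhSO2Cl in pyridine at 0 °C closes the β-lactone through the mixed anhydride, that is by carboxyl activation with retention at the carbinol carbon, to 5.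

3. Step 1. Over-reduction to the primary alcohol or incomplete conversion of the ester may occur if the aluminium hemiacetal collapses before the quench. Fallback, from 1 and back at 2: ester 1 is reduced fully with LiAlH4 (THF, 0 °C) to (15Z)-tetracos-15-en-1-ol F5, which is oxidised with Dess–Martin periodinane (CH2Cl2, NaHCO3, rt) to 2.

Further compounds
F1 | step 3 | (3R,17Z)-3-hydroxy-N-methoxy-N-methylhexacos-17-enamide | CCCCCCCC/C=C\CCCCCCCCCCCCC[C@@H](O)CC(=O)N(C)OC
F2 | step 2 | ethyl (17Z)-3-oxohexacos-17-enoate | CCCCCCCC/C=C\CCCCCCCCCCCCCC(=O)CC(=O)OCC
F3 | step 2 | ethyl (3R,17Z)-3-hydroxyhexacos-17-enoate | CCCCCCCC/C=C\CCCCCCCCCCCCC[C@@H](O)CC(=O)OCC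
F4 | step 2 | (3R,17Z)-3-hydroxyhexacos-17-enoic acid | CCCCCCCC/C=C\CCCCCCCCCCCCC[C@@H](O)CC(=O)O
F5 | step 1 | (15Z)-tetracos-15-en-1-ol | CCCCCCCC/C=C\CCCCCCCCCCCCCCO
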